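**Retrosynthetic overview**
1. The C12–C13 bond is cut last (Negishi coupling of a C-12 alkylzinc with 3-bromofuran-2(5H)-one); the exocyclic C8=C17 methylene comes from a C-8 ketone.
2. Ring B (C5–C6–C7–C8–C9–C10) is not closed as a six-membered ring. It arises by one-carbon enlargement of the five-membered ring C5–C6–C7–C8–C10 of a cis-hydrindane: the angular quaternary C-10 shifts from C-8 to exocyclic C-9 (semipinacol rearrangement of a 2-mesyloxy tertiary carbinol). This gives the C-8 ketone and the C-9 stereocentre with its C-11/C-12 chain.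
3. Enabling feature: the tertiary carbinol C-8 inside that five-membered ring, bonded to quaternary C-10, with the C-9 sulfonate anti-periplanar to the C8–C10 bond. The C-9 configuration is encoded by a Z-selective Wittig reaction on the C-8 ketone and a syn-dihydroxylation.
4. Ring A with C-4 and C-10 comes from an enantioselective copper hydride reductive aldol desymmetrisation of a 2-methylcyclopentane-1,3-dione carrying an enoate chain; H-5 comes from an ester-directed hydrogenation.
5. Ring order: five-membered ring (purchased) → ring A (step 3) → ring B by enlargement of the five-membered ring (step 12) → butenolide attached (step 16).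

Key step: step 12

Remark: the SMILES defines a cis-fused decalin with H-5, CH3-20, C-19 (CH2OAc) and the C-9 side chain on one face (labdane numbering, used for all intermediates); the route is built for this configuration, and compounds 1, 2, 4, 9, 10 and 22 are taken as purchasable.

**Route**

Step 1
Reactants: 1 2-methylcyclopentane-1,3-dione; 2 acrolein
Product: 3 3-(1-methyl-2,5-dioxocyclopentyl)propanal
Conditions: H2O, 20 °C
Reagents that add atoms: acrolein (2), C=CC=O
Why: Michael addition of the cyclic 1,3-dione to acrolein in water is a standard C-alkylation and creates the future C-10 as a still prochiral quaternary carbon.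

Step 2
Reactants: 3 3-(1-methyl-2,5-dioxocyclopentyl)propanal; 4 methyl 2-(triphenylphosphoranylidene)propanoate
Product: 5 methyl (E)-2-methyl-5-(1-methyl-2,5-dioxocyclopentyl)pent-2-enoate
Conditions: CH2Cl2, 20 °C
Reagents that add atoms: methyl 2-(triphenylphosphoranylidene)propanoate (4), COC(=O)C(C)=P(c1ccccc1)(c1ccccc1)c1ccccc1
Why: Wittig olefination with a stabilised ylide is selective for the aldehyde over the two ring ketones and should give the E-enoate that carries the future C-4 with its methyl and ester carbon.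

Step 3
Reactants: 5 methyl (E)-2-methyl-5-(1-methyl-2,5-dioxocyclopentyl)pent-2-enoate
Product: 6 methyl (3aS,4R,7aR)-3a-hydroxy-4,7a-dimethyl-1-oxooctahydro-1H-indene-4-carboxylate
Conditions: Cu(OAc)2·H2O (5 mol %), (R)- or (S)-DTBM-SEGPHOS (6 mol %; the antipode that gives the 7aR series), (EtO)2MeSiH, toluene, −20 °C; then NH4F, MeOH
Reagents that add atoms: none
Why: Copper hydride-catalysed reductive aldol cyclisation: conjugate reduction gives a copper enolate that adds to one of the two enantiotopic ring carbonyls, the chiral bisphosphine choosing the carbonyl (C-10, C-5), the short tether enforcing the cis-hydrindane ketol (OH cis to CH3-20), and the chelated chair transition state placing the ester cis to the new hydroxyl because the alternative forces the C-4 and C-10 methyl groups into a 1,3-diaxial relationship.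

Step 4
Reactants: 6 methyl (3aS,4R,7aR)-3a-hydroxy-4,7a-dimethyl-1-oxooctahydro-1H-indene-4-carboxylate
Product: 7 methyl (4R,7aR)-4,7a-dimethyl-1-oxo-2,4,5,6,7,7a-hexahydro-1H-indene-4-carboxylate
Conditions: Burgess reagent (methyl N-(triethylammoniosulfonyl)carbamate), toluene, 50 °C
Reagents that add atoms: none
Why: Burgess dehydration (syn-elimination) of the tertiary alcohol can only take a hydrogen from C-6, since C-4 and C-10 are quaternary, and its neutral conditions should keep the C5=C6 alkene from moving into conjugation with the C-8 ketone.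

Step 5
Reactants: 7 methyl (4R,7aR)-4,7a-dimethyl-1-oxo-2,4,5,6,7,7a-hexahydro-1H-indene-4-carboxylate
Product: 8 methyl (3aR,4R,7aR)-4,7a-dimethyl-1-oxooctahydro-1H-indene-4-carboxylate
Conditions: [Ir(cod)(PCy3)(py)]PF6 (5 mol %), H2 (1 atm), CH2Cl2, 20 °C
Reagents that add atoms: none
Why: Carbonyl-directed homogeneous hydrogenation: the ester carbonyl on C-4 binds the cationic iridium centre and delivers hydrogen to the alkene face on which it sits, which should set H-5 cis to the ester and to CH3-20 (cis-hydrindane).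

Step 6
Reactants: 9 (3-bromopropoxy)(tert-butyl)diphenylsilane; 10 triphenylphosphine
Product: 11 [3-(tert-butyldiphenylsilyloxy)propyl]triphenylphosphonium bromide
Conditions: MeCN, reflux
Reagents that add atoms: triphenylphosphine (10), c1ccc(cc1)P(c1ccccc1)c1ccccc1
Why: SN2 quaternisation of triphenylphosphine by the primary bromide gives the Wittig salt.

Step 7
Reactants: 8 methyl (3aR,4R,7aR)-4,7a-dimethyl-1-oxooctahydro-1H-indene-4-carboxylate; 11 [3-(tert-butyldiphenylsilyloxy)propyl]triphenylphosphonium bromide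
Product: 12 methyl (1Z,3aR,4R,7aR)-1-[3-(tert-butyldiphenylsilyloxy)propylidene]-4,7a-dimethyloctahydro-1H-indene-4-carboxylate
Conditions: 11, KHMDS, THF, 0 °C; then 8, 0 → 65 °C
Reagents that add atoms: phosphonium salt 11, CC(C)(C)[Si](OCCC[P+](c1ccccc1)(c1ccccc1)c1ccccc1)(c1ccccc1)c1ccccc1.[Br-]
Why: Wittig olefination with a salt-free non-stabilised ylide: as in the ethylidenation of 17-oxo steroids, the ylide substituent should end up cis to the more substituted α-carbon (C-10), giving the Z-alkylidene whose geometry later fixes C-9, while the hindered neopentyl ester is not attacked.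

Step 8
Reactants: 12 methyl (1Z,3aR,4R,7aR)-1-[3-(tert-butyldiphenylsilyloxy)propylidene]-4,7a-dimethyloctahydro-1H-indene-4-carboxylate
Product: 13 [(1Z,3aR,4R,7aR)-1-[3-(tert-butyldiphenylsilyloxy)propylidene]-4,7a-dimethyloctahydro-1H-inden-4-yl]methanol
Conditions: LiAlH4, THF, 0 → 40 °C
Reagents that add atoms: none
Why: LiAlH4 reduction of the ester gives the C-19 primary alcohol; the trisubstituted alkene and the silyl ether are inert.

Step 9
Reactants: 13 [(1Z,3aR,4R,7aR)-1-[3-(tert-butyldiphenylsilyloxy)propylidene]-4,7a-dimethyloctahydro-1H-inden-4-yl]methanol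
Product: 14 [(1Z,3aR,4R,7aR)-1-[3-(tert-butyldiphenylsilyloxy)propylidene]-4,7a-dimethyloctahydro-1H-inden-4-yl]methyl acetate
Conditions: Ac2O, pyridine, DMAP (cat.), CH2Cl2, 20 °C
Reagents that add atoms: acetic anhydride, CC(=O)OC(C)=O
Why: DMAP-catalysed acetylation installs the C-19 acetate of the target, which also masks the primary hydroxyl during the later sulfonylation.

Step 10
Reactants: 14 [(1Z,3aR,4R,7aR)-1-[3-(tert-butyldiphenylsilyloxy)propylidene]-4,7a-dimethyloctahydro-1H-inden-4-yl]methyl acetate
Product: 15 [(1R,3aS,4R,7aR)-1-[(1S)-3-(tert-butyldiphenylsilyloxy)-1-hydroxypropyl]-1-hydroxy-4,7a-dimethyloctahydro-1H-inden-4-yl]methyl acetate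
Conditions: OsO4 (5 mol %), NMO, acetone/H2O, 20 °C
Reagents that add atoms: osmium tetroxide (catalytic oxygen carrier), O=[Os](=O)(=O)=O; N-methylmorpholine N-oxide, C[N+]1([O-])CCOCC1; water, O
Why: Upjohn syn-dihydroxylation of the only alkene is expected on the convex face of the cis-hydrindane (the face of CH3-20 and H-5; the other face is screened by C-1 and the C-4 quaternary centre), which together with the Z geometry sets C-8 (R) and the C-9 carbinol (S).

Step 11
Reactants: 15 [(1R,3aS,4R,7aR)-1-[(1S)-3-(tert-butyldiphenylsilyloxy)-1-hydroxypropyl]-1-hydroxy-4,7a-dimethyloctahydro-1H-inden-4-yl]methyl acetate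
Product: 16 [(1R,3aS,4R,7aR)-1-[(1S)-3-(tert-butyldiphenylsilyloxy)-1-(methanesulfonyloxy)propyl]-1-hydroxy-4,7a-dimethyloctahydro-1H-inden-4-yl]methyl acetate
Conditions: MsCl, Et3N, CH2Cl2, −30 °C; used crude
Reagents that add atoms: methanesulfonyl chloride, CS(=O)(=O)Cl
Why: Sulfonylation through the sulfene discriminates the secondary C-9 hydroxyl from the hindered tertiary C-8 hydroxyl.

Step 12
Reactants: 16 [(1R,3aS,4R,7aR)-1-[(1S)-3-(tert-butyldiphenylsilyloxy)-1-(methanesulfonyloxy)propyl]-1-hydroxy-4,7a-dimethyloctahydro-1H-inden-4-yl]methyl acetate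
Product: 17 [(1R,4aR,5S,8aR)-5-[2-(tert-butyldiphenylsilyloxy)ethyl]-1,4a-dimethyl-6-oxodecahydronaphthalen-1-yl]methyl acetate
Conditions: Et3Al (3 equiv), CH2Cl2, −78 → 0 °C
Reagents that add atoms: none
Why: Semipinacol rearrangement of a 2-sulfonyloxy tertiary carbinol: Et3Al turns the C-8 hydroxyl into an aluminium alkoxide and, as a Lewis acid, pulls off the C-9 mesylate while the C8–C10 bond, anti-periplanar to C9–OMs, migrates to C-9 and the alkoxide collapses to the C-8 ketone; the closest known reactions are the aluminium-promoted 1,2-shift of 2-mesyloxy carbinols and the D-homoannulation of 17-hydroxy-20-sulfonyloxy steroids, in which the angular quaternary carbon of a hydrindane migrates in the same way. Ring B is not closed by a cyclisation: the five-membered ring C5–C6–C7–C8–C10 is enlarged by one atom when exocyclic C-9 is inserted between C-8 and C-10 through a suprafacial 1,2-alkyl shift. C-9 is the only new stereocentre and forms with inversion, so its configuration is dictated by the (S)-carbinol set from the Z-alkene by syn-osmylation, while the migrating C-10 keeps its configuration and carries CH3-20 and ring A with it. The step needs C-10 to migrate in preference to C-7 and to closure of the C-8 oxygen onto C-9 (spiro-epoxide): the rotamer with C-10 anti to the mesylate puts the side chain between the small oxygen and C-10 and is the least crowded of the three, the fully substituted C-10 has the higher migratory aptitude, and the covalent O–Al bond makes the oxygen a poor nucleophile. In one operation the step gives the cis-decalin, the C-8 carbonyl needed for the exocyclic methylene and the complete C-11/C-12 chain on C-9 in the target configuration.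

Step 13
Reactants: 17 [(1R,4aR,5S,8aR)-5-[2-(tert-butyldiphenylsilyloxy)ethyl]-1,4a-dimethyl-6-oxodecahydronaphthalen-1-yl]methyl acetate
Product: 18 [(1R,4aS,5R,8aR)-5-[2-(tert-butyldiphenylsilyloxy)ethyl]-1,4a-dimethyl-6-methylidenedecahydronaphthalen-1-yl]methyl acetate
Conditions: Zn, CH2Br2, TiCl4, THF, 0 °C; then 17, CH2Cl2, 20 °C
Reagents that add atoms: dibromomethane, BrCBr
Why: Takai–Lombardo methylenation converts the hindered C-8 ketone into the exocyclic methylene under non-basic conditions, so the epimerisable C-9 centre and the acetate are not touched.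

Step 14
Reactants: 18 [(1R,4aS,5R,8aR)-5-[2-(tert-butyldiphenylsilyloxy)ethyl]-1,4a-dimethyl-6-methylidenedecahydronaphthalen-1-yl]methyl acetate
Product: 19 [(1R,4aS,5R,8aR)-5-(2-hydroxyethyl)-1,4a-dimethyl-6-methylidenedecahydronaphthalen-1-yl]methyl acetate
Conditions: TBAF, AcOH, THF, 20 °C
Reagents that add atoms: none
Why: Fluoride-mediated cleavage of the silyl ether, buffered with acetic acid so that the acetate stays in place.

Step 15
Reactants: 19 [(1R,4aS,5R,8aR)-5-(2-hydroxyethyl)-1,4a-dimethyl-6-methylidenedecahydronaphthalen-1-yl]methyl acetate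
Product: 20 [(1R,4aS,5R,8aR)-5-(2-iodoethyl)-1,4a-dimethyl-6-methylidenedecahydronaphthalen-1-yl]methyl acetate
Conditions: I2, PPh3, imidazole, CH2Cl2, 0 °C
Reagents that add atoms: iodine, II
Why: Garegg–Samuelsson (Appel-type) iodination of the primary alcohol runs under neutral conditions compatible with the exocyclic alkene and the acetate.

Step 16
Reactants: 20 [(1R,4aS,5R,8aR)-5-(2-iodoethyl)-1,4a-dimethyl-6-methylidenedecahydronaphthalen-1-yl]methyl acetate; 22 3-bromofuran-2(5H)-one
Product: 23 [(1R,4aS,5R,8aR)-1,4a-dimethyl-6-methylidene-5-[2-(2-oxo-2,5-dihydrofuran-3-yl)ethyl]decahydronaphthalen-1-yl]methyl acetate (target), via alkylzinc iodide 21 (not isolated)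
Conditions: Zn dust (TMSCl, BrCH2CH2Br), DMA, 40 °C; then 22, PdCl2(dppf) (5 mol %), THF, 20 → 40 °C
Reagents that add atoms: 3-bromofuran-2(5H)-one (22), O=C1OCC=C1Br
Why: Zinc insertion into the primary iodide followed by Negishi coupling (zerovalent palladium cycle) with the α-bromobutenolide forms the C12–C13 bond under base-free conditions that leave the butenolide, acetate and exocyclic alkene untouched.

**Compound list**

1 | 2-methylcyclopentane-1,3-dione | CC1C(=O)CCC1=O | starting material
2 | acrolein | C=CC=O | starting material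
3 | 3-(1-methyl-2,5-dioxocyclopentyl)propanal | O=CCCC1(C)C(=O)CCC1=O | intermediate
4 | methyl 2-(triphenylphosphoranylidene)propanoate | COC(=O)C(C)=P(c1ccccc1)(c1ccccc1)c1ccccc1 | starting material
5 | methyl (E)-2-methyl-5-(1-methyl-2,5-dioxocyclopentyl)pent-2-enoate | COC(=O)/C(C)=C/CCC1(C)C(=O)CCC1=O | intermediate
6 | methyl (3aS,4R,7aR)-3a-hydroxy-4,7a-dimethyl-1-oxooctahydro-1H-indene-4-carboxylate (cis-fused; OH, CO2CH3 and 7a-CH3 on one face) | O=C1CC[C@@]2(O)[C@](C)(C(=O)OC)CCC[C@@]12C | intermediate
7 | methyl (4R,7aR)-4,7a-dimethyl-1-oxo-2,4,5,6,7,7a-hexahydro-1H-indene-4-carboxylate (CO2CH3 cis to 7a-CH3) | O=C1CC=C2[C@](C)(C(=O)OC)CCC[C@@]12C | intermediate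
8 | methyl (3aR,4R,7aR)-4,7a-dimethyl-1-oxooctahydro-1H-indene-4-carboxylate (cis-fused; 3a-H, CO2CH3 and 7a-CH3 on one face) | O=C1CC[C@H]2[C@](C)(C(=O)OC)CCC[C@@]12C | intermediate
9 | (3-bromopropoxy)(tert-butyl)diphenylsilane | CC(C)(C)[Si](OCCCBr)(c1ccccc1)c1ccccc1 | starting material
10 | triphenylphosphine | c1ccc(cc1)P(c1ccccc1)c1ccccc1 | starting material
11 | [3-(tert-butyldiphenylsilyloxy)propyl]triphenylphosphonium bromide | CC(C)(C)[Si](OCCC[P+](c1ccccc1)(c1ccccc1)c1ccccc1)(c1ccccc1)c1ccccc1.[Br-] | intermediate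
12 | methyl (1Z,3aR,4R,7aR)-1-[3-(tert-butyldiphenylsilyloxy)propylidene]-4,7a-dimethyloctahydro-1H-indene-4-carboxylate (side chain cis to C-7a) | CC(C)(C)[Si](c1ccccc1)(c1ccccc1)OCC/C=C1/CC[C@H]2[C@](C)(C(=O)OC)CCC[C@@]12C | intermediate
13 | [(1Z,3aR,4R,7aR)-1-[3-(tert-butyldiphenylsilyloxy)propylidene]-4,7a-dimethyloctahydro-1H-inden-4-yl]methanol | CC(C)(C)[Si](c1ccccc1)(c1ccccc1)OCC/C=C1/CC[C@H]2[C@](C)(CO)CCC[C@@]12C | intermediate
14 | [(1Z,3aR,4R,7aR)-1-[3-(tert-butyldiphenylsilyloxy)propylidene]-4,7a-dimethyloctahydro-1H-inden-4-yl]methyl acetate | CC(C)(C)[Si](c1ccccc1)(c1ccccc1)OCC/C=C1/CC[C@H]2[C@](C)(COC(C)=O)CCC[C@@]12C | intermediate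
15 | [(1R,3aS,4R,7aR)-1-[(1S)-3-(tert-butyldiphenylsilyloxy)-1-hydroxypropyl]-1-hydroxy-4,7a-dimethyloctahydro-1H-inden-4-yl]methyl acetate (C-1 hydroxyl on the face of 7a-CH3) | CC(C)(C)[Si](c1ccccc1)(c1ccccc1)OCC[C@H](O)[C@@]1(O)CC[C@H]2[C@](C)(COC(C)=O)CCC[C@@]12C | intermediate
16 | [(1R,3aS,4R,7aR)-1-[(1S)-3-(tert-butyldiphenylsilyloxy)-1-(methanesulfonyloxy)propyl]-1-hydroxy-4,7a-dimethyloctahydro-1H-inden-4-yl]methyl acetate | CC(C)(C)[Si](c1ccccc1)(c1ccccc1)OCC[C@H](OS(C)(=O)=O)[C@@]1(O)CC[C@H]2[C@](C)(COC(C)=O)CCC[C@@]12C | intermediate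
17 | [(1R,4aR,5S,8aR)-5-[2-(tert-butyldiphenylsilyloxy)ethyl]-1,4a-dimethyl-6-oxodecahydronaphthalen-1-yl]methyl acetate (cis-decalin; 8a-H, 4a-CH3, CH2OAc and C-5 chain on one face) | O=C1CC[C@H]2[C@](C)(COC(C)=O)CCC[C@@]2(C)[C@@H]1CCO[Si](c1ccccc1)(c1ccccc1)C(C)(C)C | intermediate
18 | [(1R,4aS,5R,8aR)-5-[2-(tert-butyldiphenylsilyloxy)ethyl]-1,4a-dimethyl-6-methylidenedecahydronaphthalen-1-yl]methyl acetate | C=C1CC[C@H]2[C@](C)(COC(C)=O)CCC[C@@]2(C)[C@@H]1CCO[Si](c1ccccc1)(c1ccccc1)C(C)(C)C | intermediate
19 | [(1R,4aS,5R,8aR)-5-(2-hydroxyethyl)-1,4a-dimethyl-6-methylidenedecahydronaphthalen-1-yl]methyl acetate | C=C1CC[C@H]2[C@](C)(COC(C)=O)CCC[C@@]2(C)[C@@H]1CCO | intermediate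
20 | [(1R,4aS,5R,8aR)-5-(2-iodoethyl)-1,4a-dimethyl-6-methylidenedecahydronaphthalen-1-yl]methyl acetate | C=C1CC[C@H]2[C@](C)(COC(C)=O)CCC[C@@]2(C)[C@@H]1CCI | intermediate
21 | [(1R,4aS,5R,8aR)-5-[2-(iodozincio)ethyl]-1,4a-dimethyl-6-methylidenedecahydronaphthalen-1-yl]methyl acetate (alkylzinc iodide, not isolated) | C=C1CC[C@H]2[C@](C)(COC(C)=O)CCC[C@@]2(C)[C@@H]1CC[Zn]I | intermediate
22 | 3-bromofuran-2(5H)-one | O=C1OCC=C1Br | starting material
23 | [(1R,4aS,5R,8aR)-1,4a-dimethyl-6-methylidene-5-[2-(2-oxo-2,5-dihydrofuran-3-yl)ethyl]decahydronaphthalen-1-yl]methyl acetate | C=C1CC[C@H]2[C@](C)(COC(C)=O)CCC[C@@]2(C)[C@@H]1CCC1=CCOC1=O | target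

**Step count**
Total: 16 steps. Longest linear sequence: 15 steps (steps 1–5 and 7–16).

**Three steps most likely to fail**

Step 3. The chiral copper enolate may differentiate the two enantiotopic ring carbonyls poorly, or the aldolate may revert (retro-aldol), so that enantio- or diastereoselectivity is lost. The fallback separates enantiocontrol from ring closure and runs from 5 back to 6. Corey–Bakshi–Shibata reduction of 5 (2-methyl-CBS-oxazaborolidine as the antipode giving (1S,2S)-F1, catecholborane, toluene, −60 °C) would reduce one ring carbonyl to give the hydroxy ketone methyl (E)-5-[(1S,2S)-2-hydroxy-1-methyl-5-oxocyclopentyl]-2-methylpent-2-enoate F1. Excess [(Ph3P)CuH]6 (toluene, −40 → 20 °C) would then close ring A by a substrate-controlled reductive aldol addition to the remaining carbonyl, giving the diol ester methyl (1S,3aS,4R,7aS)-1,3a-dihydroxy-4,7a-dimethyloctahydro-1H-indene-4-carboxylate F2. Dess–Martin oxidation of its secondary alcohol returns to 6.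

Step 7. The olefination of the neopentyl ketone may lose geometric control and give a Z/E mixture, which steps 10–12 would turn into the C-9 epimer of 17. In the fallback C-9 is set by a carbonyl reduction instead of by alkene geometry; it runs from 14 (carried as the Z/E mixture) back to 15. Osmylation would give 15 together with its C-9 epimer, the diol [(1R,3aS,4R,7aR)-1-[(1R)-3-(tert-butyldiphenylsilyloxy)-1-hydroxypropyl]-1-hydroxy-4,7a-dimethyloctahydro-1H-inden-4-yl]methyl acetate F3. Parikh–Doering oxidation (SO3·pyridine, DMSO, Et3N) of the secondary hydroxyl converges both on the hydroxy ketone [(1R,3aS,4R,7aR)-1-[3-(tert-butyldiphenylsilyloxy)propanoyl]-1-hydroxy-4,7a-dimethyloctahydro-1H-inden-4-yl]methyl acetate F4. Chelation-controlled reduction with Zn(BH4)2 (Et2O, −30 °C; hydride enters the zinc chelate from the side of C-7, away from quaternary C-10) should return 15 alone, which rejoins the route at step 11.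

Step 12. Instead of the 1,2-shift, the C-8 oxygen may close onto C-9 (spiro-epoxide formation), or C-7 may migrate in place of C-10. The fallback is a halohydrin-salt ring enlargement and runs from 16 to 17. DBU (CH2Cl2, 20 °C) would deliberately close 16, with inversion at C-9, to the spiro-epoxide [(1R,3'R,3aS,4R,7aR)-3'-[2-(tert-butyldiphenylsilyloxy)ethyl]-4,7a-dimethyloctahydrospiro[indene-1,2'-oxiran]-4-yl]methyl acetate F5. LiI (THF, reflux) would reopen it at the less substituted C-9 with a second inversion. The lithium alkoxide of the resulting iodohydrin has the same relative arrangement as 16 but a better leaving group, and should undergo the known halohydrin-salt 1,2-shift (third inversion at C-9) to 17.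

Further compounds
F1 | step 3 | methyl (E)-5-[(1S,2S)-2-hydroxy-1-methyl-5-oxocyclopentyl]-2-methylpent-2-enoate | COC(=O)/C(C)=C/CC[C@]1(C)C(=O)CC[C@@H]1O
F2 | step 3 | methyl (1S,3aS,4R,7aS)-1,3a-dihydroxy-4,7a-dimethyloctahydro-1H-indene-4-carboxylate | O[C@H]1CC[C@@]2(O)[C@](C)(C(=O)OC)CCC[C@@]12C
F3 | step 7 | [(1R,3aS,4R,7aR)-1-[(1R)-3-(tert-butyldiphenylsilyloxy)-1-hydroxypropyl]-1-hydroxy-4,7a-dimethyloctahydro-1H-inden-4-yl]methyl acetate | CC(C)(C)[Si](c1ccccc1)(c1ccccc1)OCC[C@@H](O)[C@@]1(O)CC[C@H]2[C@](C)(COC(C)=O)CCC[C@@]12C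
F4 | step 7 | [(1R,3aS,4R,7aR)-1-[3-(tert-butyldiphenylsilyloxy)propanoyl]-1-hydroxy-4,7a-dimethyloctahydro-1H-inden-4-yl]methyl acetate | CC(C)(C)[Si](c1ccccc1)(c1ccccc1)OCCC(=O)[C@@]1(O)CC[C@H]2[C@](C)(COC(C)=O)CCC[C@@]12C
F5 | step 12 | [(1R,3'R,3aS,4R,7aR)-3'-[2-(tert-butyldiphenylsilyloxy)ethyl]-4,7a-dimethyloctahydrospiro[indene-1,2'-oxiran]-4-yl]methyl acetate | CC(C)(C)[Si](c1ccccc1)(c1ccccc1)OCC[C@H]1O[C@@]12CC[C@H]3[C@](C)(COC(C)=O)CCC[C@@]23C
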